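At early times the solid held the substrate and the partner stood at full charge. I needed the number that would carry the answer.

solid substrate 1.0 M; partner 0.700 M; protic impurity 0.200 M; time 20 h

1. amount of target at 20 h, in percent of the solid substrate charged
2. the change that raises the amount of target at 20 h, in percent of the solid substrate charged most ("none" if none brings more than 2 percentage points) (theta / gamma / zeta / none)
3. amount of target at 20 h, in percent of the solid substrate charged, after gamma

- theta: doubling the solubility in step 6, all else as stated
- gamma: doubling the dissolution coefficient of step 6, all else as stated
- zeta: doubling the amount of partner, all else as stated

- percentages count the solid substrate that a species holds: one side product counts as two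
- for a step with 2 of a species take k times the square, and two of it per event
- solid, in amounts per volume of the solution: solid substrate
- at the start none of the solid substrate is in solution
- run time (flask): 20 h

    2 partner → homo dimer (k1 = 0.012 /M/min)
    partner + protic impurity → quenched reagent (k2 = 0.017 /M/min)
    2 dissolved substrate → side product (k3 = 0.013 /M/min)
    dissolved substrate + partner → target (k4 = 0.013 /M/min)
    partner → decomposed reagent (k5 = 0.0011 /min)
    solid substrate ⇌ dissolved substrate, rate k6*(cs6 - [dissolved substrate]) while solid is left; crystals form when [dissolved substrate] > cs6 (cs6 = 0.14 M, k6 = 0.030 /min)

Target forms at its constant times dissolved substrate times partner, so I looked for the level of dissolved substrate. For late times, with the partner term dropped and solid left, I set dissolving equal to the step to side product: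

level × level + b × level = b × solubility, with b = 1.15 M

I tested each number in turn, as a fraction of the charge. Doubling the solubility gave 23.3%. Doubling the dissolution coefficient gave 13.2%. Doubling the constant of the side-product step gave 11.6%. Doubling the solubility gave a higher fraction than either of the others. The solid charge stands nowhere in the balance.

The number itself is the plateau fraction, 12.6%, the share of the charge in solution where dissolving meets the side-product step.

I let partner fall by dimerisation and a pseudo-first-order loss, with impurity held at its charge:

target ≈ k4 × plateau × ln(1 + 2 k1 × partner / (k2 × impurity + k5)) / (2 k1) = 10.6%

Partner's first half-life by dimerisation, 59.5 min, is longer than the 33.3 min that dissolved substrate takes to come up, but of like size. So I committed to less than 10.6%, and to theta.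

The forecast gave 8.1%, theta as best, and 9.5% after gamma; it began from “Partner is lost mainly by dimerisation”.

The simulation gave 8.21%, with theta best at 4.7 percentage points, and 9.39% after gamma. The forecast stood.

In this flask target and homo dimer formed in the first hours: partner was at 22.7% of its charge by 2.00 h, with target at 3.87%, and at 1.83% by 10.0 h, with target at 7.74%. Afterwards side product grew to 46.5% by 20.0 h, while dissolved substrate stood at 12.6%, against the plateau fraction of 12.6%.

For the neighbour with 1.7 M of solid, the same level over the larger charge gives 7.42%, and the same target concentration gives 4.83%. That neighbour computed 7.42% dissolved and 4.83% target.

The constants used here are made up; the result is computed.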